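**Plan**

Locants follow the target's bicyclo[3.2.1]octane skeleton and are kept for the same atoms in every precursor: C1 (allyl bridgehead), C2=C3(OMe), C4 (OH), C5 (bridgehead H), C6 (aryl), C7 (Me), C8 (C=O).
Retrosynthesis: removing O-methyl and O-silyl leads to the 3,8-dione. Its two ketones are 1,4-related through C1–C2, which is the retron of a donor–acceptor cyclopropane C1–C2–C8 (donor oxygen on C8, acceptor C3=O on C2).
Re-forming C2–C8 shrinks the six-membered ring C1–C2–C3–C4–C5–C8 to the five-membered ketone ring C8–C2–C3–C4–C5 of a tricyclo[3.3.0.0(2,8)]octan-3-one. That tricycle is cut at C1–C2 and C2–C8 to a diazoketone hanging on a cyclopentene enol silane. Earlier cuts are C7–CH3, C1–allyl, C4–C5 and C6–aryl.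
Forward: the cyclopentane C8–C1–C7–C6–C5 comes from a 4-silyloxycyclopentenone and is loaded by aryl conjugate addition/glyoxylate aldol, elimination, α-allylation and methyl cuprate addition. A [2+1] addition then closes the cyclopropane and the five-membered ring, and fragmentation expands that ring to six.
Stereochemistry: the single stereocentre of the starting enone (erased in step 2) is relayed to C6 (anti addition), C5 (anti to aryl), C4 (closed aldol transition state) and C7 (anti to aryl). Quaternary C1 is dictated by the tether in the key step.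

Key step: step 8

Remark: the four carbon building blocks (silyloxy enone, aryl Grignard solution, ethyl glyoxylate, allylstannane) are taken as commercial. Ethereal diazomethane is generated separately just before use.

Step 1
Reactants: 1 (R)-4-(tert-butyldimethylsilyloxy)cyclopent-2-en-1-one; 2 3,4-dimethoxyphenylmagnesium bromide; 3 ethyl glyoxylate
Product: 5 ethyl (2R)-2-[(1S,2S,3R)-3-(tert-butyldimethylsilyloxy)-2-(3,4-dimethoxyphenyl)-5-oxocyclopentyl]-2-hydroxyacetate, via bromomagnesium enolate 4 (not isolated)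
Conditions: 2, CuBr·SMe2 (cat.), THF, −78 °C, then 1; then 3 (freshly cracked monomer), −78 °C; aq NH4Cl
Reagents that add atoms: none
Why: Copper-catalysed conjugate addition with aldol trapping of the regiodefined enolate (three-component coupling) should bring the aryl group to C6 anti to OTBS and the aldehyde to C5 anti to the aryl group, while the ring-locked E-enolate reacts through a closed Zimmerman–Traxler chair to give the anti aldol, that is (R) at C4.

Step 2
Reactants: 5 ethyl (2R)-2-[(1S,2S,3R)-3-(tert-butyldimethylsilyloxy)-2-(3,4-dimethoxyphenyl)-5-oxocyclopentyl]-2-hydroxyacetate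
Product: 7 ethyl (2R)-2-(tert-butyldimethylsilyloxy)-2-[(1S,2S)-2-(3,4-dimethoxyphenyl)-5-oxocyclopent-3-en-1-yl]acetate, via hydroxy enone 6 (not isolated)
Conditions: DBU (cat.), CH2Cl2, 0 °C; then 2,6-lutidine, TBSOTf, −78 °C
Reagents that add atoms: tert-butyldimethylsilyl triflate, CC(C)(C)[Si](C)(C)OS(=O)(=O)C(F)(F)F
Why: In this E1cB elimination followed by O-silylation, silanolate on C7 is a far better leaving group than the free hydroxyl on C4, so only the ring C7–O bond should be lost (through the unhindered C1H2), and C4, C5 and C6 are not touched.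

Step 3
Reactants: 7 ethyl (2R)-2-(tert-butyldimethylsilyloxy)-2-[(1S,2S)-2-(3,4-dimethoxyphenyl)-5-oxocyclopent-3-en-1-yl]acetate
Product: 8 ethyl (2R)-2-(tert-butyldimethylsilyloxy)-2-[(1S,5R)-5-(3,4-dimethoxyphenyl)-3-iodo-2-oxocyclopent-3-en-1-yl]acetate
Conditions: I2, pyridine, CH2Cl2, 0 °C → rt
Reagents that add atoms: iodine, II
Why: α-Iodination of the enone by the pyridine addition–iodination–elimination sequence (Baylis–Hillman-type activation) can act only at the α-vinylic carbon C1 and leaves all stereocentres alone (the C6 descriptor changes by priority only).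

Step 4
Reactants: 8 ethyl (2R)-2-(tert-butyldimethylsilyloxy)-2-[(1S,5R)-5-(3,4-dimethoxyphenyl)-3-iodo-2-oxocyclopent-3-en-1-yl]acetate; 9 allyltributylstannane
Product: 10 ethyl (2R)-2-(tert-butyldimethylsilyloxy)-2-[(1S,5S)-3-allyl-5-(3,4-dimethoxyphenyl)-2-oxocyclopent-3-en-1-yl]acetate
Conditions: Pd2(dba)3 (cat.), AsPh3, CuI (cat.), NMP, rt
Reagents that add atoms: none
Why: Stille coupling of an α-iodoenone under soft-ligand/copper co-catalysis proceeds at room temperature without base, so the allyl group should arrive on C1 while the base-sensitive benzylic C6–H is spared.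

Step 5
Reactants: 10 ethyl (2R)-2-(tert-butyldimethylsilyloxy)-2-[(1S,5S)-3-allyl-5-(3,4-dimethoxyphenyl)-2-oxocyclopent-3-en-1-yl]acetate
Product: 12 ethyl (2R)-2-(tert-butyldimethylsilyloxy)-2-[(1S,4S,5S)-3-allyl-2-(tert-butyldimethylsilyloxy)-5-(3,4-dimethoxyphenyl)-4-methylcyclopent-2-en-1-yl]acetate, via lithium enolate 11 (not isolated)
Conditions: Me2CuLi (from MeLi, CuI), Et2O, −78 °C; then TBSOTf, −78 → 0 °C
Reagents that add atoms: lithium dimethylcuprate, [Li+].C[Cu-]C; tert-butyldimethylsilyl triflate, CC(C)(C)[Si](C)(C)OS(=O)(=O)C(F)(F)F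
Why: Cuprate conjugate addition with O-silyl trapping should deliver methyl to C7 anti to the vicinal C6 aryl group and freeze the enolate regiospecifically as the tetrasubstituted enol silane C8=C1, which deprotonation could not provide.

Step 6
Reactants: 12 ethyl (2R)-2-(tert-butyldimethylsilyloxy)-2-[(1S,4S,5S)-3-allyl-2-(tert-butyldimethylsilyloxy)-5-(3,4-dimethoxyphenyl)-4-methylcyclopent-2-en-1-yl]acetate
Product: 13 (2R)-2-(tert-butyldimethylsilyloxy)-2-[(1S,4S,5S)-3-allyl-2-(tert-butyldimethylsilyloxy)-5-(3,4-dimethoxyphenyl)-4-methylcyclopent-2-en-1-yl]acetic acid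
Conditions: Me3SnOH, 1,2-dichloroethane, 70 °C; cold dilute HCl wash
Reagents that add atoms: trimethyltin hydroxide, C[Sn](C)(C)O
Why: Near-neutral tin hydroxide ester hydrolysis cleaves the ethyl ester without epimerising C4 and should leave both the hindered enol silane and the silyl ether in place, and the ring ketone is masked so no β-elimination can occur.

Step 7
Reactants: 13 (2R)-2-(tert-butyldimethylsilyloxy)-2-[(1S,4S,5S)-3-allyl-2-(tert-butyldimethylsilyloxy)-5-(3,4-dimethoxyphenyl)-4-methylcyclopent-2-en-1-yl]acetic acid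
Product: 15 (3R)-3-(tert-butyldimethylsilyloxy)-1-diazo-3-[(1S,4S,5S)-3-allyl-2-(tert-butyldimethylsilyloxy)-5-(3,4-dimethoxyphenyl)-4-methylcyclopent-2-en-1-yl]propan-2-one, via acid chloride 14 (not isolated)
Conditions: 1-chloro-N,N,2-trimethylprop-1-en-1-amine, CH2Cl2, 0 °C; then CH2N2, Et3N, Et2O, 0 °C
Reagents that add atoms: diazomethane, C=[N+]=[N-]
Why: Acid chloride formation with the α-chloroenamine releases no HCl, and acylation of diazomethane in the presence of Et3N (first stage of the Arndt–Eistert sequence) introduces C2 as the diazo carbon under conditions the enol silane tolerates.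

Step 8
Reactants: 15 (3R)-3-(tert-butyldimethylsilyloxy)-1-diazo-3-[(1S,4S,5S)-3-allyl-2-(tert-butyldimethylsilyloxy)-5-(3,4-dimethoxyphenyl)-4-methylcyclopent-2-en-1-yl]propan-2-one
Product: 17 (1S,4R,5S,6S,7S)-1-allyl-4-(tert-butyldimethylsilyloxy)-6-(3,4-dimethoxyphenyl)-7-methylbicyclo[3.2.1]octane-3,8-dione, via siloxycyclopropane 16 (not isolated)
Conditions: Rh2(cap)4 (cat.), CH2Cl2, 40 °C, slow addition of 15; then Et3N·3HF, rt
Reagents that add atoms: none
Why: Rh(II) converts the diazoketone into an electrophilic carbenoid at C2 that adds to the most electron-rich π bond within reach, the enol silane C8=C1, in an intramolecular [2+1] cycloaddition that closes the cyclopropane C1–C2–C8 and, through the tether C3–C4–C5, the five-membered ketone ring C8–C2–C3–C4–C5 (bicyclo[3.1.0]hexan-2-one mode of closure, known from cyclopent-2-enylacetyl diazomethane giving tricyclo[3.3.0.0(2,8)]octan-3-one). In 16 the bond C2–C8 joins the siloxy donor carbon to the α-keto acceptor carbon, so removal of silicon by fluoride triggers a retro-aldol-type (homo-De Mayo) heterolysis of exactly this bond, the known opening of 2-siloxycyclopropyl carbonyl compounds to 1,4-dicarbonyls. Because C2–C8 is the bond shared by the cyclopropane and the five-membered ring, its cleavage inserts C1 into that ring: the cyclopentanone becomes the six-membered ring C1–C2–C3–C4–C5–C8, C8 is released as the bridging ketone, and the C2=C3 enol is protonated to the C3 ketone. The only new stereocentre that survives, quaternary C1, is fixed by the tether, since the carbenoid can reach the ring only from the face that carries the C5 side chain, which places C2 cis to C4 and pushes the allyl group to the other face. The step needs chemoselectivity (enol silane against the allyl C=C, the benzylic C6–H and the arene), which is secured by the nucleophilicity and proximity of the enol silane, the trans aryl group and the carboxamidate catalyst; it also needs bond selectivity in the opening, which is secured by the donor/acceptor pair because cleavage of C1–C8 or C1–C2 gives no stabilised enol. Et3N·3HF is mild enough that the ordinary secondary silyl ether on C4 should stay in place.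

Step 9
Reactants: 17 (1S,4R,5S,6S,7S)-1-allyl-4-(tert-butyldimethylsilyloxy)-6-(3,4-dimethoxyphenyl)-7-methylbicyclo[3.2.1]octane-3,8-dione
Product: 19 (1R,4R,5S,6S,7S)-1-allyl-4-(tert-butyldimethylsilyloxy)-6-(3,4-dimethoxyphenyl)-3-methoxy-7-methylbicyclo[3.2.1]oct-2-en-8-one, via potassium enolate 18 (not isolated)
Conditions: KHMDS, THF, −78 °C; then Me2SO4, DMPU, −78 → −20 °C
Reagents that add atoms: dimethyl sulfate, COS(=O)(=O)OC
Why: In this kinetic enolisation and enolate O-alkylation the base should take a proton from C2H2 rather than the hindered, oxygen-bearing C4–H (C8 has only bridgehead α-carbons and cannot enolise), and the hard electrophile with a dissociated potassium enolate should attack oxygen because C2 is neopentylic next to quaternary C1.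

Step 10
Reactants: 19 (1R,4R,5S,6S,7S)-1-allyl-4-(tert-butyldimethylsilyloxy)-6-(3,4-dimethoxyphenyl)-3-methoxy-7-methylbicyclo[3.2.1]oct-2-en-8-one
Product: 20 (1R,4R,5S,6S,7S)-1-allyl-6-(3,4-dimethoxyphenyl)-4-hydroxy-3-methoxy-7-methylbicyclo[3.2.1]oct-2-en-8-one
Conditions: TBAF, AcOH (1:1), THF, 0 °C → rt
Reagents that add atoms: none
Why: Buffered fluoride desilylation breaks only the O–Si bond, so C4 keeps its configuration, and the near-neutral medium avoids both retro-aldol opening of the β-hydroxy ketone and hydrolysis of the methyl enol ether.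

**Compound list**

1 | (R)-4-(tert-butyldimethylsilyloxy)cyclopent-2-en-1-one | O=C1C=C[C@H](O[Si](C)(C)C(C)(C)C)C1 | starting material
2 | 3,4-dimethoxyphenylmagnesium bromide | COc1ccc([Mg]Br)cc1OC | starting material
3 | ethyl glyoxylate | CCOC(=O)C=O | starting material
4 | bromomagnesium (3S,4R)-4-(tert-butyldimethylsilyloxy)-3-(3,4-dimethoxyphenyl)cyclopent-1-en-1-olate | Br[Mg]OC1=C[C@@H](c2ccc(OC)c(OC)c2)[C@H](O[Si](C)(C)C(C)(C)C)C1 | intermediate
5 | ethyl (2R)-2-[(1S,2S,3R)-3-(tert-butyldimethylsilyloxy)-2-(3,4-dimethoxyphenyl)-5-oxocyclopentyl]-2-hydroxyacetate | O=C1C[C@@H](O[Si](C)(C)C(C)(C)C)[C@H](c2ccc(OC)c(OC)c2)[C@H]1[C@@H](O)C(=O)OCC | intermediate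
6 | ethyl (2R)-2-[(1S,2S)-2-(3,4-dimethoxyphenyl)-5-oxocyclopent-3-en-1-yl]-2-hydroxyacetate | O=C1C=C[C@H](c2ccc(OC)c(OC)c2)[C@H]1[C@@H](O)C(=O)OCC | intermediate
7 | ethyl (2R)-2-(tert-butyldimethylsilyloxy)-2-[(1S,2S)-2-(3,4-dimethoxyphenyl)-5-oxocyclopent-3-en-1-yl]acetate | O=C1C=C[C@H](c2ccc(OC)c(OC)c2)[C@H]1[C@@H](O[Si](C)(C)C(C)(C)C)C(=O)OCC | intermediate
8 | ethyl (2R)-2-(tert-butyldimethylsilyloxy)-2-[(1S,5R)-5-(3,4-dimethoxyphenyl)-3-iodo-2-oxocyclopent-3-en-1-yl]acetate | O=C1C(I)=C[C@H](c2ccc(OC)c(OC)c2)[C@H]1[C@@H](O[Si](C)(C)C(C)(C)C)C(=O)OCC | intermediate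
9 | allyltributylstannane | C=CC[Sn](CCCC)(CCCC)CCCC | starting material
10 | ethyl (2R)-2-(tert-butyldimethylsilyloxy)-2-[(1S,5S)-3-allyl-5-(3,4-dimethoxyphenyl)-2-oxocyclopent-3-en-1-yl]acetate | O=C1C(CC=C)=C[C@H](c2ccc(OC)c(OC)c2)[C@H]1[C@@H](O[Si](C)(C)C(C)(C)C)C(=O)OCC | intermediate
11 | lithium enolate (C8=C1) from methyl addition to 10, methyl trans to aryl | [Li+].C=CCC1=C([O-])[C@H]([C@@H](O[Si](C)(C)C(C)(C)C)C(=O)OCC)[C@@H](c2ccc(OC)c(OC)c2)[C@@H]1C | intermediate
12 | ethyl (2R)-2-(tert-butyldimethylsilyloxy)-2-[(1S,4S,5S)-3-allyl-2-(tert-butyldimethylsilyloxy)-5-(3,4-dimethoxyphenyl)-4-methylcyclopent-2-en-1-yl]acetate | C=CCC1=C(O[Si](C)(C)C(C)(C)C)[C@H]([C@@H](O[Si](C)(C)C(C)(C)C)C(=O)OCC)[C@@H](c2ccc(OC)c(OC)c2)[C@@H]1C | intermediate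
13 | (2R)-2-(tert-butyldimethylsilyloxy)-2-[(1S,4S,5S)-3-allyl-2-(tert-butyldimethylsilyloxy)-5-(3,4-dimethoxyphenyl)-4-methylcyclopent-2-en-1-yl]acetic acid | C=CCC1=C(O[Si](C)(C)C(C)(C)C)[C@H]([C@@H](O[Si](C)(C)C(C)(C)C)C(=O)O)[C@@H](c2ccc(OC)c(OC)c2)[C@@H]1C | intermediate
14 | acid chloride of 13 | C=CCC1=C(O[Si](C)(C)C(C)(C)C)[C@H]([C@@H](O[Si](C)(C)C(C)(C)C)C(=O)Cl)[C@@H](c2ccc(OC)c(OC)c2)[C@@H]1C | intermediate
15 | (3R)-3-(tert-butyldimethylsilyloxy)-1-diazo-3-[(1S,4S,5S)-3-allyl-2-(tert-butyldimethylsilyloxy)-5-(3,4-dimethoxyphenyl)-4-methylcyclopent-2-en-1-yl]propan-2-one | C=CCC1=C(O[Si](C)(C)C(C)(C)C)[C@H]([C@@H](O[Si](C)(C)C(C)(C)C)C(=O)C=[N+]=[N-])[C@@H](c2ccc(OC)c(OC)c2)[C@@H]1C | intermediate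
16 | 8-allyl-1,4-bis(tert-butyldimethylsilyloxy)-6-(3,4-dimethoxyphenyl)-7-methyltricyclo[3.3.0.0(2,8)]octan-3-one, cyclopropane on the ring face that carried the side chain, aryl trans to methyl | C=CC[C@]12[C@]3(O[Si](C)(C)C(C)(C)C)[C@H]1C(=O)[C@H](O[Si](C)(C)C(C)(C)C)[C@@H]3[C@@H](c1ccc(OC)c(OC)c1)[C@@H]2C | intermediate
17 | (1S,4R,5S,6S,7S)-1-allyl-4-(tert-butyldimethylsilyloxy)-6-(3,4-dimethoxyphenyl)-7-methylbicyclo[3.2.1]octane-3,8-dione | C=CC[C@@]12CC(=O)[C@H](O[Si](C)(C)C(C)(C)C)[C@@H](C1=O)[C@@H](c1ccc(OC)c(OC)c1)[C@@H]2C | intermediate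
18 | potassium C2=C3 enolate of 17 | [K+].C=CC[C@@]12C=C([O-])[C@H](O[Si](C)(C)C(C)(C)C)[C@@H](C1=O)[C@@H](c1ccc(OC)c(OC)c1)[C@@H]2C | intermediate
19 | (1R,4R,5S,6S,7S)-1-allyl-4-(tert-butyldimethylsilyloxy)-6-(3,4-dimethoxyphenyl)-3-methoxy-7-methylbicyclo[3.2.1]oct-2-en-8-one | C=CC[C@@]12C=C(OC)[C@H](O[Si](C)(C)C(C)(C)C)[C@@H](C1=O)[C@@H](c1ccc(OC)c(OC)c1)[C@@H]2C | intermediate
20 | (1R,4R,5S,6S,7S)-1-allyl-6-(3,4-dimethoxyphenyl)-4-hydroxy-3-methoxy-7-methylbicyclo[3.2.1]oct-2-en-8-one | C=CC[C@@]12C=C(OC)[C@H](O)[C@@H](C1=O)[C@@H](c1ccc(OC)c(OC)c1)[C@@H]2C | target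

Total step count: 10. Longest linear sequence: 10 steps (from 1).

**Steps most likely to fail**

Step 8. The carbenoid may be diverted into insertion into the cis-disposed benzylic C6–H bond or into attack on the allyl π bond. The endocyclic cyclopropane bond also overlaps poorly with the ketone π system at the outset and may open reluctantly.
The fallback is a polar route without a carbene that sets out from ester 12. Chloromethyllithium (ICH2Cl, MeLi·LiBr, THF, −78 °C) homologates the ester to the chloromethyl ketone F1. TASF at low temperature then cleaves the enol silane faster than the alkyl silyl ether to give the naked enolate F2. This enolate closes the C1–C2 bond by 6-(enolendo)-exo-tet alkylation from the only face the tether allows. In this variant the six-membered ring is closed directly. The route is rejoined at dione 17.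

Step 9. Competing C-methylation at C2 may occur, or proton exchange may move the enolate to the C4 side and scramble C4.
The fallback sets out from 17. Buffered TBAF gives the ketol F3, and oxidation (Dess–Martin periodinane or Cu(OAc)2) gives the 3,4-diketone. This diketone can enolise only towards C2 and should therefore exist as the diosphenol F4. TMSCHN2 methylates the acidic enol oxygen to the methoxy enedione F5. Luche reduction (NaBH4, CeCl3, MeOH, −78 °C) should then deliver hydride to the conjugated C4 ketone from the face syn to C8, away from the C6–C7 bridge, giving the endo alcohol. The route is rejoined at target 20. This detour also funnels any material of the wrong C4 configuration into 20.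

Step 2. Retro-aldol/re-aldol scrambling of C4 and C5 may occur in the free aldol under the amidine base. The base may also shift the enone double bond into conjugation with the arene, which would erase C6.
The fallback reverses the order of events and sets out from enolate 4 (made from 1 and 2 as in step 1). Protonation gives the ketone F6, and DBU elimination gives the aryl enone F7. LDA at −78 °C forms the cross-conjugated lithium enolate F8 by kinetic α′-deprotonation. Addition of 3 then gives the anti aldol trans to the aryl group through the same closed transition state. In this order the aldol never meets an amine base. The route is rejoined at hydroxy enone 6, which is silylated to 7.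

**Further compounds**

F1 | step 8 | (3R)-3-(tert-butyldimethylsilyloxy)-1-chloro-3-[(1S,4S,5S)-3-allyl-2-(tert-butyldimethylsilyloxy)-5-(3,4-dimethoxyphenyl)-4-methylcyclopent-2-en-1-yl]propan-2-one | C=CCC1=C(O[Si](C)(C)C(C)(C)C)[C@H]([C@@H](O[Si](C)(C)C(C)(C)C)C(=O)CCl)[C@@H](c2ccc(OC)c(OC)c2)[C@@H]1C
F2 | step 8 | tris(dimethylamino)sulfonium C8=C1 enolate of the chloromethyl ketone | CN(C)[S+](N(C)C)N(C)C.C=CCC1=C([O-])[C@H]([C@@H](O[Si](C)(C)C(C)(C)C)C(=O)CCl)[C@@H](c2ccc(OC)c(OC)c2)[C@@H]1C
F3 | step 9 | (1S,4R,5S,6S,7S)-1-allyl-6-(3,4-dimethoxyphenyl)-4-hydroxy-7-methylbicyclo[3.2.1]octane-3,8-dione | C=CC[C@@]12CC(=O)[C@H](O)[C@@H](C1=O)[C@@H](c1ccc(OC)c(OC)c1)[C@@H]2C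
F4 | step 9 | (1R,5R,6S,7S)-1-allyl-6-(3,4-dimethoxyphenyl)-3-hydroxy-7-methylbicyclo[3.2.1]oct-2-ene-4,8-dione (target locants) | C=CC[C@@]12C=C(O)C(=O)[C@@H](C1=O)[C@@H](c1ccc(OC)c(OC)c1)[C@@H]2C
F5 | step 9 | (1R,5R,6S,7S)-1-allyl-6-(3,4-dimethoxyphenyl)-3-methoxy-7-methylbicyclo[3.2.1]oct-2-ene-4,8-dione (target locants) | C=CC[C@@]12C=C(OC)C(=O)[C@@H](C1=O)[C@@H](c1ccc(OC)c(OC)c1)[C@@H]2C
F6 | step 2 | (3S,4R)-4-(tert-butyldimethylsilyloxy)-3-(3,4-dimethoxyphenyl)cyclopentan-1-one | O=C1C[C@@H](O[Si](C)(C)C(C)(C)C)[C@H](c2ccc(OC)c(OC)c2)C1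
F7 | step 2 | (R)-4-(3,4-dimethoxyphenyl)cyclopent-2-en-1-one | O=C1C=C[C@H](c2ccc(OC)c(OC)c2)C1
F8 | step 2 | lithium cross-conjugated enolate of (R)-4-(3,4-dimethoxyphenyl)cyclopent-2-en-1-one | [Li+].[O-]C1=C[C@@H](c2ccc(OC)c(OC)c2)C=C1
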